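**Retrosynthetic overview**

- The target is a naringenin unit joined through C3 to C3′ of an apigenin unit. The last operations are hydrogenolysis of six benzyl ethers and, before it, a base-free thioether–stannane coupling that makes the aryl–C2 bond of the flavone from a flavanone bromide and a 2-methylsulfanylchromone.
- Key disconnection: the C4–C4a bond of the flavanone. Ring A is a phloroglucinol ring (O1, O5, O7) whose two carbons ortho to O1 are equivalent and each para to an alkoxy group. Ring C can therefore be closed last by intramolecular Friedel–Crafts acylation of a 3-aryloxy-2,3-diarylpropanoic acid in which C2 and C3 are already fixed.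
- The O1–C2 aryl ether comes from SN2 opening, with inversion, of a cis-β-lactone at its benzylic carbon by 3,5-bis(benzyloxy)phenoxide; cis plus inversion leads to the 2,3-trans series.
- The cis-β-lactone comes from an Evans syn-aldol of an (S)-4-benzyloxazolidinone arylacetyl imide with 4-(benzyloxy)benzaldehyde, then hydrolysis and carboxyl-activated lactonisation.
- Ring order: oxetanone (transient), then ring C of the flavanone (key step); the pyranone ring of the apigenin half is built in a two-step side branch from an acetophenone and CS2.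

Key step: step 7

Remark on the chemistry: the 2,3-trans arrangement of a 2,3-diarylchroman-4-one is taken to be the more stable one at the enolisable C3, so only C2 has to be protected against base and acid after ring closure. 3,5-Bis(benzyloxy)phenol and 1-[2,4-bis(benzyloxy)-6-hydroxyphenyl]ethan-1-one are taken to be purchasable.

**Route**

Step 1
Reactants: 1 2-(5-bromo-2-hydroxyphenyl)acetic acid
Product: 3 2-[2-(benzyloxy)-5-bromophenyl]acetic acid, via benzyl ester 2 (not isolated)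
Conditions: BnBr (2.4 equiv), K2CO3, DMF, 60 °C; then 2 M NaOH, MeOH, 60 °C; dilute HCl work-up
Reagents that add atoms: benzyl bromide, BrCc1ccccc1; sodium hydroxide, [Na+].[OH-]
Why: Double O-alkylation (Williamson ether and ester formation) followed by saponification of the ester alone should leave the phenol benzyl ether and the free acid; no stereocentre is involved.

Step 2
Reactants: 3 2-[2-(benzyloxy)-5-bromophenyl]acetic acid; 4 (S)-4-benzyloxazolidin-2-one
Product: 6 (S)-4-benzyl-3-{2-[2-(benzyloxy)-5-bromophenyl]acetyl}oxazolidin-2-one, via mixed pivalic anhydride 5 (not isolated)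
Conditions: t-BuCOCl, Et3N, THF, −20 °C; then LiCl, 4, −20 °C to rt
Reagents that add atoms: none
Why: N-Acylation of the oxazolidinone through the mixed anhydride (LiCl/Et3N variant) is a standard imide formation for arylacetic acids and leaves the auxiliary stereocentre untouched.

Step 3
Reactants: 6 (S)-4-benzyl-3-{2-[2-(benzyloxy)-5-bromophenyl]acetyl}oxazolidin-2-one; 7 4-(benzyloxy)benzaldehyde
Product: 9 (S)-4-benzyl-3-{(2S,3S)-2-[2-(benzyloxy)-5-bromophenyl]-3-[4-(benzyloxy)phenyl]-3-hydroxypropanoyl}oxazolidin-2-one, via Z-boron enolate 8 (not isolated)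
Conditions: Bu2BOTf, i-Pr2NEt, CH2Cl2, −78 to 0 °C; 7, −78 to 0 °C; pH 7 buffer, MeOH, 30% H2O2, 0 °C
Reagents that add atoms: none
Why: Evans syn-aldol: the Z-dibutylboron enolate should react through a closed chair transition state on the face opposite the auxiliary benzyl group, which sets both new centres as (2S,3S), syn.

Step 4
Reactants: 9 (S)-4-benzyl-3-{(2S,3S)-2-[2-(benzyloxy)-5-bromophenyl]-3-[4-(benzyloxy)phenyl]-3-hydroxypropanoyl}oxazolidin-2-one
Product: 11 (2S,3S)-2-[2-(benzyloxy)-5-bromophenyl]-3-[4-(benzyloxy)phenyl]-3-hydroxypropanoic acid, via peroxy acid 10 (not isolated)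
Conditions: LiOH, 30% H2O2, THF/H2O, 0 °C; then aq. Na2SO3; dilute HCl to pH 3
Reagents that add atoms: hydrogen peroxide, OO
Why: Hydroperoxide hydrolysis of the imide attacks the exocyclic carbonyl selectively, and the weakly basic medium at 0 °C should avoid retro-aldol and α-epimerisation, so both centres are kept and the auxiliary is recovered.

Step 5
Reactants: 11 (2S,3S)-2-[2-(benzyloxy)-5-bromophenyl]-3-[4-(benzyloxy)phenyl]-3-hydroxypropanoic acid
Product: 13 (3S,4S)-3-[2-(benzyloxy)-5-bromophenyl]-4-[4-(benzyloxy)phenyl]oxetan-2-one, via mixed sulfonic anhydride 12 (not isolated)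
Conditions: PhSO2Cl (2 equiv), pyridine, 0 °C; cold aqueous work-up, no chromatography, used at once
Reagents that add atoms: none
Why: β-Lactonisation by carboxyl activation (the hydroxyl attacks the activated carbonyl in a 4-exo-trig closure) breaks no bond at either stereocentre, so the syn acid should give the cis-lactone with retention at both.

Step 6
Reactants: 13 (3S,4S)-3-[2-(benzyloxy)-5-bromophenyl]-4-[4-(benzyloxy)phenyl]oxetan-2-one; 14 3,5-bis(benzyloxy)phenol
Product: 16 (2S,3R)-3-[3,5-bis(benzyloxy)phenoxy]-2-[2-(benzyloxy)-5-bromophenyl]-3-[4-(benzyloxy)phenyl]propanoic acid, via potassium phenoxide 15 (not isolated)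
Conditions: 14 (1.3 equiv), KN(SiMe3)2 (1.2 equiv), THF, 0 °C; then 13, THF/DMF, −20 to 0 °C; cold dilute HCl work-up
Reagents that add atoms: none
Why: Phenoxide opening of a β-lactone by alkyl–oxygen cleavage (SN2) at the benzylic C4 should invert that centre and give the (2S,3R) acid; attack at the acyl carbon is reversible, β-elimination from the lactone enolate is stereoelectronically blocked, and the potassium counter-ion in a dipolar aprotic medium favours O- over C-alkylation of the ambident phenoxide.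

Step 7
Reactants: 16 (2S,3R)-3-[3,5-bis(benzyloxy)phenoxy]-2-[2-(benzyloxy)-5-bromophenyl]-3-[4-(benzyloxy)phenyl]propanoic acid
Product: 18 (2R,3S)-5,7-bis(benzyloxy)-3-[2-(benzyloxy)-5-bromophenyl]-2-[4-(benzyloxy)phenyl]chroman-4-one, via acid chloride 17 (not isolated)
Conditions: 1-chloro-N,N,2-trimethylprop-1-en-1-amine (1.1 equiv), CH2Cl2, 0 °C; then 2,6-di-tert-butylpyridine (1.5 equiv), SnCl4 (1.1 equiv), −78 °C; cold aq. NaHCO3 quench
Reagents that add atoms: none
Why: The chloroenamine converts the acid into acyl chloride 17 without releasing HCl, and SnCl4 then generates an acylium-type complex that attacks ring A at a carbon ortho to the ether oxygen and para to a benzyloxy group, the proton being taken up by the hindered pyridine; this is an intramolecular Friedel–Crafts acylation, the known way from 3-aryloxypropanoic acids to chroman-4-ones. Ring C closes as a six-membered ring with the attacked arene bond inside the new ring (endo to the arene, exo to the acyl C=O), and because the two ortho carbons of the 3,5-bis(benzyloxy)phenoxy ring are equivalent only one regioisomer can form. No stereocentre is created: C2 (R) and C3 (S) of 18 are C3 and C2 of the acid and should be carried over with retention, since no bond to either is broken. The step needs acylation to outrun ionisation of the p-benzyloxybenzylic C–O bond (which would scramble C2) and the five-membered closure onto ring B (an indanone); ring A, a phloroglucinol triether, is far more nucleophilic than ring B, whose free ortho positions are meta to its donor, and −78 °C with one equivalent of SnCl4 and the pyridine buffer should keep the ether intact. A cold quench limits SnCl4-assisted loss of the peri C5 benzyl ether, and should C3 epimerise, the trans isomer is the one expected at equilibrium.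

Step 8
Reactants: 18 (2R,3S)-5,7-bis(benzyloxy)-3-[2-(benzyloxy)-5-bromophenyl]-2-[4-(benzyloxy)phenyl]chroman-4-one
Product: 19 (2R,3S)-5,7-bis(benzyloxy)-3-[2-(benzyloxy)-5-(trimethylstannyl)phenyl]-2-[4-(benzyloxy)phenyl]chroman-4-one
Conditions: (Me3Sn)2 (1.5 equiv), Pd(PPh3)4 (5 mol %), toluene, 100 °C
Reagents that add atoms: hexamethylditin, C[Sn](C)(C)[Sn](C)(C)C
Why: Palladium-catalysed stannylation of the aryl bromide with a distannane (Stille-type) runs without base, so the enolisable C3 and the C2–O1 bond, which base would open by retro-oxa-Michael reaction, should stay untouched.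

Step 9
Reactants: 20 1-[2,4-bis(benzyloxy)-6-hydroxyphenyl]ethan-1-one
Product: 21 5,7-bis(benzyloxy)-4-hydroxy-2H-chromene-2-thione
Conditions: KOt-Bu (3.2 equiv), CS2, THF, 0 °C to rt; dilute HCl
Reagents that add atoms: carbon disulfide, S=C=S
Why: Claisen-type condensation of the ketone enolate with CS2 and ring closure by the phenoxide with loss of hydrosulfide is the established way from 2-hydroxyacetophenones to 2-sulfanylchromones.

Step 10
Reactants: 21 5,7-bis(benzyloxy)-4-hydroxy-2H-chromene-2-thione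
Product: 22 5,7-bis(benzyloxy)-2-(methylsulfanyl)-4H-chromen-4-one
Conditions: MeI (1.1 equiv), K2CO3, acetone, rt
Reagents that add atoms: iodomethane, CI
Why: S-Alkylation of the soft thione sulfur should give the 2-methylsulfanylchromone, a vinylogous thioester.

Step 11
Reactants: 19 (2R,3S)-5,7-bis(benzyloxy)-3-[2-(benzyloxy)-5-(trimethylstannyl)phenyl]-2-[4-(benzyloxy)phenyl]chroman-4-one; 22 5,7-bis(benzyloxy)-2-(methylsulfanyl)-4H-chromen-4-one
Product: 23 (2R,3S)-5,7-bis(benzyloxy)-3-{2-(benzyloxy)-5-[5,7-bis(benzyloxy)-4-oxo-4H-chromen-2-yl]phenyl}-2-[4-(benzyloxy)phenyl]chroman-4-one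
Conditions: Pd(PPh3)4 (5 mol %), Cu(O2C-C6H3(OH)Me) (monovalent copper 3-methylsalicylate, 2 equiv), THF, 50 °C
Reagents that add atoms: none
Why: Liebeskind–Srogl-type thioether–stannane coupling: the copper carboxylate activates the C–S bond and takes up the thiolate while zerovalent palladium joins the two carbons, all without base, so the flavanone stereocentres should survive.

Step 12
Reactants: 23 (2R,3S)-5,7-bis(benzyloxy)-3-{2-(benzyloxy)-5-[5,7-bis(benzyloxy)-4-oxo-4H-chromen-2-yl]phenyl}-2-[4-(benzyloxy)phenyl]chroman-4-one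
Product: 24 (2R,3S)-3-[5-(5,7-dihydroxy-4-oxo-4H-chromen-2-yl)-2-hydroxyphenyl]-5,7-dihydroxy-2-(4-hydroxyphenyl)chroman-4-one
Conditions: H2 (1 atm), 10% Pd/C, THF/MeOH, rt
Reagents that add atoms: none
Why: Neutral hydrogenolysis of the six benzyl ethers over Pd/C, stopped at full conversion, should spare the chromone C2=C3 bond and the flavanone C2–O1 bond and touches neither stereocentre.

**Compound list**

1 | 2-(5-bromo-2-hydroxyphenyl)acetic acid | OC(=O)Cc1cc(Br)ccc1O | starting material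
2 | benzyl 2-[2-(benzyloxy)-5-bromophenyl]acetate | O=C(OCc1ccccc1)Cc1cc(Br)ccc1OCc1ccccc1 | intermediate
3 | 2-[2-(benzyloxy)-5-bromophenyl]acetic acid | OC(=O)Cc1cc(Br)ccc1OCc1ccccc1 | intermediate
4 | (S)-4-benzyloxazolidin-2-one | O=C1N[C@@H](Cc2ccccc2)CO1 | starting material
5 | 2-[2-(benzyloxy)-5-bromophenyl]acetic pivalic anhydride | CC(C)(C)C(=O)OC(=O)Cc1cc(Br)ccc1OCc1ccccc1 | intermediate
6 | (S)-4-benzyl-3-{2-[2-(benzyloxy)-5-bromophenyl]acetyl}oxazolidin-2-one | O=C(Cc1cc(Br)ccc1OCc1ccccc1)N1C(=O)OC[C@@H]1Cc1ccccc1 | intermediate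
7 | 4-(benzyloxy)benzaldehyde | O=Cc1ccc(OCc2ccccc2)cc1 | starting material
8 | Z-dibutylboron enolate of imide 6 | CCCCB(CCCC)O/C(=C\c1cc(Br)ccc1OCc1ccccc1)N1C(=O)OC[C@@H]1Cc1ccccc1 | intermediate
9 | (S)-4-benzyl-3-{(2S,3S)-2-[2-(benzyloxy)-5-bromophenyl]-3-[4-(benzyloxy)phenyl]-3-hydroxypropanoyl}oxazolidin-2-one | O=C([C@@H](c1cc(Br)ccc1OCc1ccccc1)[C@H](O)c1ccc(OCc2ccccc2)cc1)N1C(=O)OC[C@@H]1Cc1ccccc1 | intermediate
10 | (2S,3S)-2-[2-(benzyloxy)-5-bromophenyl]-3-[4-(benzyloxy)phenyl]-3-hydroxypropaneperoxoic acid | OOC(=O)[C@@H](c1cc(Br)ccc1OCc1ccccc1)[C@H](O)c1ccc(OCc2ccccc2)cc1 | intermediate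
11 | (2S,3S)-2-[2-(benzyloxy)-5-bromophenyl]-3-[4-(benzyloxy)phenyl]-3-hydroxypropanoic acid | OC(=O)[C@@H](c1cc(Br)ccc1OCc1ccccc1)[C@H](O)c1ccc(OCc2ccccc2)cc1 | intermediate
12 | mixed anhydride of acid 11 and benzenesulfonic acid | O=C(OS(=O)(=O)c1ccccc1)[C@@H](c1cc(Br)ccc1OCc1ccccc1)[C@H](O)c1ccc(OCc2ccccc2)cc1 | intermediate
13 | (3S,4S)-3-[2-(benzyloxy)-5-bromophenyl]-4-[4-(benzyloxy)phenyl]oxetan-2-one (cis) | O=C1[C@@H](c2cc(Br)ccc2OCc2ccccc2)[C@@H](c2ccc(OCc3ccccc3)cc2)O1 | intermediate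
14 | 3,5-bis(benzyloxy)phenol | Oc1cc(OCc2ccccc2)cc(OCc2ccccc2)c1 | starting material
15 | potassium 3,5-bis(benzyloxy)phenoxide | [K+].[O-]c1cc(OCc2ccccc2)cc(OCc2ccccc2)c1 | intermediate
16 | (2S,3R)-3-[3,5-bis(benzyloxy)phenoxy]-2-[2-(benzyloxy)-5-bromophenyl]-3-[4-(benzyloxy)phenyl]propanoic acid | O=C(O)[C@@H](c1cc(Br)ccc1OCc1ccccc1)[C@H](c1ccc(OCc2ccccc2)cc1)Oc1cc(OCc2ccccc2)cc(OCc2ccccc2)c1 | intermediate
17 | (2S,3R)-3-[3,5-bis(benzyloxy)phenoxy]-2-[2-(benzyloxy)-5-bromophenyl]-3-[4-(benzyloxy)phenyl]propanoyl chloride | O=C(Cl)[C@@H](c1cc(Br)ccc1OCc1ccccc1)[C@H](c1ccc(OCc2ccccc2)cc1)Oc1cc(OCc2ccccc2)cc(OCc2ccccc2)c1 | intermediate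
18 | (2R,3S)-5,7-bis(benzyloxy)-3-[2-(benzyloxy)-5-bromophenyl]-2-[4-(benzyloxy)phenyl]chroman-4-one | O=C1c2c(OCc3ccccc3)cc(OCc3ccccc3)cc2O[C@@H](c2ccc(OCc3ccccc3)cc2)[C@@H]1c1cc(Br)ccc1OCc1ccccc1 | intermediate
19 | (2R,3S)-5,7-bis(benzyloxy)-3-[2-(benzyloxy)-5-(trimethylstannyl)phenyl]-2-[4-(benzyloxy)phenyl]chroman-4-one | O=C1c2c(OCc3ccccc3)cc(OCc3ccccc3)cc2O[C@@H](c2ccc(OCc3ccccc3)cc2)[C@@H]1c1cc([Sn](C)(C)C)ccc1OCc1ccccc1 | intermediate
20 | 1-[2,4-bis(benzyloxy)-6-hydroxyphenyl]ethan-1-one | CC(=O)c1c(O)cc(OCc2ccccc2)cc1OCc1ccccc1 | starting material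
21 | 5,7-bis(benzyloxy)-4-hydroxy-2H-chromene-2-thione | S=C1C=C(O)c2c(OCc3ccccc3)cc(OCc3ccccc3)cc2O1 | intermediate
22 | 5,7-bis(benzyloxy)-2-(methylsulfanyl)-4H-chromen-4-one | CSc1cc(=O)c2c(OCc3ccccc3)cc(OCc3ccccc3)cc2o1 | intermediate
23 | (2R,3S)-5,7-bis(benzyloxy)-3-{2-(benzyloxy)-5-[5,7-bis(benzyloxy)-4-oxo-4H-chromen-2-yl]phenyl}-2-[4-(benzyloxy)phenyl]chroman-4-one | O=C1c2c(OCc3ccccc3)cc(OCc3ccccc3)cc2O[C@@H](c2ccc(OCc3ccccc3)cc2)[C@@H]1c1cc(-c2cc(=O)c3c(OCc4ccccc4)cc(OCc4ccccc4)cc3o2)ccc1OCc1ccccc1 | intermediate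
24 | (2R,3S)-3-[5-(5,7-dihydroxy-4-oxo-4H-chromen-2-yl)-2-hydroxyphenyl]-5,7-dihydroxy-2-(4-hydroxyphenyl)chroman-4-one | O=C1c2c(O)cc(O)cc2O[C@@H](c2ccc(O)cc2)[C@@H]1c1cc(-c2cc(=O)c3c(O)cc(O)cc3o2)ccc1O | target

**Step count and risks**

Total step count: 12. Longest linear sequence: 10 steps (steps 1 to 8, 11 and 12, from 1 to 24); steps 9 and 10 form the side branch.

The three steps most likely to fail:

Step 7. The SnCl4 complex may ionise the p-benzyloxybenzylic C–O bond before the acyl group has closed the ring. That would scramble C2, alkylate ring A at carbon, or strip the peri benzyl ether. The fallback closes ring C with reversed polarity (Parham-type anionic cycloacylation) and sets out from 13 and 14. Phenol 14 would be iodinated ortho to the hydroxyl (NIS, CH2Cl2, 0 °C) to 3,5-bis(benzyloxy)-2-iodophenol F6. Its potassium salt would open lactone 13 as in step 6 to (2S,3R)-3-[3,5-bis(benzyloxy)-2-iodophenoxy]-2-[2-(benzyloxy)-5-bromophenyl]-3-[4-(benzyloxy)phenyl]propanoic acid F7. Amide coupling (EDC·HCl, MeNHOMe·HCl, N-methylmorpholine) would give the N-methoxy-N-methylamide F8. Iodine–magnesium exchange with i-PrMgCl·LiCl at −40 °C, selective for the iodide over the bromide, and attack of the aryl magnesium on the amide would return the route at 18 without any Lewis acid.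

Step 6. Lactone 13 carries a p-alkoxyphenyl group at C4 and may lose CO2 to the Z-stilbene or react through an ion pair, so that inversion is incomplete. The phenoxide may also attack at carbon or trigger retro-aldol cleavage after acyl attack. Leakage at this centre gives the syn diastereomer of 16, which can be removed, and does not give the enantiomer. The fallback avoids the lactone and any enolisable carbonyl during ether formation; it sets out from 9. Reductive removal of the auxiliary (LiBH4, THF/MeOH) would give (1S,2R)-2-[2-(benzyloxy)-5-bromophenyl]-1-[4-(benzyloxy)phenyl]propane-1,3-diol F1. Silylation of the primary hydroxyl (TBSCl, imidazole) would give the mono-silyl ether F2. A Mitsunobu reaction with 14 (PPh3, DIAD, toluene, 0 °C) would invert the benzylic carbinol and give the aryl ether F3. Bu4NF would free the primary alcohol F4. Dess–Martin oxidation would give the aldehyde F5, and Pinnick oxidation (NaClO2, NaH2PO4, 2-methyl-2-butene) would return the route at 16.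

Step 11. Transmetalation of the electron-rich arylstannane may be slower than protodestannylation, or the C–S bond of the chromone may not be activated in the presence of the flavanone. The fallback moves the coupling to the base-stable acid and sets out from 16. Miyaura-type borylation with B2(OH)4 (Pd(OAc)2, XPhos, KOAc, EtOH, 80 °C) would give the boronic acid F9. Liebeskind–Srogl coupling with 22 (Pd2(dba)3, tri(2-furyl)phosphine, Cu(O2C-C4H3S) as the monovalent copper thiophene-2-carboxylate, THF, 50 °C) would give the flavone-bearing acid F10. Ring closure as in step 7, with extra SnCl4 for the chromone carbonyl, would pass through the acid chloride F11 and return the route at 23.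

**Further compounds**

F1 | step 6 | (1S,2R)-2-[2-(benzyloxy)-5-bromophenyl]-1-[4-(benzyloxy)phenyl]propane-1,3-diol | OC[C@@H](c1cc(Br)ccc1OCc1ccccc1)[C@H](O)c1ccc(OCc2ccccc2)cc1
F2 | step 6 | (1S,2R)-2-[2-(benzyloxy)-5-bromophenyl]-1-[4-(benzyloxy)phenyl]-3-[(tert-butyldimethylsilyl)oxy]propan-1-ol | CC(C)(C)[Si](C)(C)OC[C@@H](c1cc(Br)ccc1OCc1ccccc1)[C@H](O)c1ccc(OCc2ccccc2)cc1
F3 | step 6 | [(2R,3R)-3-[3,5-bis(benzyloxy)phenoxy]-2-[2-(benzyloxy)-5-bromophenyl]-3-[4-(benzyloxy)phenyl]propoxy](tert-butyl)dimethylsilane | CC(C)(C)[Si](C)(C)OC[C@@H](c1cc(Br)ccc1OCc1ccccc1)[C@@H](Oc1cc(OCc2ccccc2)cc(OCc2ccccc2)c1)c1ccc(OCc2ccccc2)cc1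
F4 | step 6 | (2R,3R)-3-[3,5-bis(benzyloxy)phenoxy]-2-[2-(benzyloxy)-5-bromophenyl]-3-[4-(benzyloxy)phenyl]propan-1-ol | OC[C@@H](c1cc(Br)ccc1OCc1ccccc1)[C@@H](Oc1cc(OCc2ccccc2)cc(OCc2ccccc2)c1)c1ccc(OCc2ccccc2)cc1
F5 | step 6 | (2S,3R)-3-[3,5-bis(benzyloxy)phenoxy]-2-[2-(benzyloxy)-5-bromophenyl]-3-[4-(benzyloxy)phenyl]propanal | O=C[C@@H](c1cc(Br)ccc1OCc1ccccc1)[C@@H](Oc1cc(OCc2ccccc2)cc(OCc2ccccc2)c1)c1ccc(OCc2ccccc2)cc1
F6 | step 7 | 3,5-bis(benzyloxy)-2-iodophenol | Oc1cc(OCc2ccccc2)cc(OCc2ccccc2)c1I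
F7 | step 7 | (2S,3R)-3-[3,5-bis(benzyloxy)-2-iodophenoxy]-2-[2-(benzyloxy)-5-bromophenyl]-3-[4-(benzyloxy)phenyl]propanoic acid | O=C(O)[C@@H](c1cc(Br)ccc1OCc1ccccc1)[C@H](c1ccc(OCc2ccccc2)cc1)Oc1cc(OCc2ccccc2)cc(OCc2ccccc2)c1I
F8 | step 7 | (2S,3R)-3-[3,5-bis(benzyloxy)-2-iodophenoxy]-2-[2-(benzyloxy)-5-bromophenyl]-3-[4-(benzyloxy)phenyl]-N-methoxy-N-methylpropanamide | CON(C)C(=O)[C@@H](c1cc(Br)ccc1OCc1ccccc1)[C@H](c1ccc(OCc2ccccc2)cc1)Oc1cc(OCc2ccccc2)cc(OCc2ccccc2)c1I
F9 | step 11 | (2S,3R)-3-[3,5-bis(benzyloxy)phenoxy]-2-[2-(benzyloxy)-5-(dihydroxyboranyl)phenyl]-3-[4-(benzyloxy)phenyl]propanoic acid | O=C(O)[C@@H](c1cc(B(O)O)ccc1OCc1ccccc1)[C@H](c1ccc(OCc2ccccc2)cc1)Oc1cc(OCc2ccccc2)cc(OCc2ccccc2)c1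
F10 | step 11 | (2S,3R)-3-[3,5-bis(benzyloxy)phenoxy]-2-{2-(benzyloxy)-5-[5,7-bis(benzyloxy)-4-oxo-4H-chromen-2-yl]phenyl}-3-[4-(benzyloxy)phenyl]propanoic acid | O=C(O)[C@@H](c1cc(-c2cc(=O)c3c(OCc4ccccc4)cc(OCc4ccccc4)cc3o2)ccc1OCc1ccccc1)[C@H](c1ccc(OCc2ccccc2)cc1)Oc1cc(OCc2ccccc2)cc(OCc2ccccc2)c1
F11 | step 11 | (2S,3R)-3-[3,5-bis(benzyloxy)phenoxy]-2-{2-(benzyloxy)-5-[5,7-bis(benzyloxy)-4-oxo-4H-chromen-2-yl]phenyl}-3-[4-(benzyloxy)phenyl]propanoyl chloride | O=C(Cl)[C@@H](c1cc(-c2cc(=O)c3c(OCc4ccccc4)cc(OCc4ccccc4)cc3o2)ccc1OCc1ccccc1)[C@H](c1ccc(OCc2ccccc2)cc1)Oc1cc(OCc2ccccc2)cc(OCc2ccccc2)c1
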